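Two questions stand for this flask: for the target you compare how fast isomerisation relaxes with how fast dormant form feeds it, and for the dissolved gas you compare that feed with gas transfer.

starting material 0.083 M; gas phase 8.1 mM (held); catalyst 0.18 mM; time 2.5 min

    starting material + dissolved gas + catalyst → catalyst + target (k1 = 5.6 × 10⁵ /M²/s)
    gas phase ⇌ dissolved gas, rate k2*(csat - [dissolved gas]) (k2 = 0.40 /s, csat = 8.1 mM)
    starting material ⇌ dormant form (K3 = 4.8, k3 = 0.039 /s)
    target + catalyst ⇌ isomer of the product + catalyst, rate k4*[catalyst]*[target] forward; the back reaction follows from the equilibrium constant (K4 = 2.8, k4 = 290 /M/s)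

* the target standing at 2.5 min, as a percentage of the starting material charged
* concentration of dissolved gas in solution at 2.5 min, in percent of saturation

- at the start none of the gas is dissolved
- run time (flask): 2.5 min

Work in fractions of the charge. Target's equilibrium share of product is 0.263. Turn the question round: target stands far above that share if relaxation is no faster than the feed's decay. So compare the two.

1. Burst. Step 1 removes dissolved gas at 8.37 /s, faster than the transfer coefficient 0.40 /s, so transfer is the rate-limiting step, converting 0.0390 /s of the charge. Starting material also goes dormant at 0.039 /s times its fraction. Replace that falling fraction by its mean, 0.5: the dormant share is 0.333, after 17.1 s. Integrating the curve gives 0.307, a small error.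

2. Bleed. Dormant form returns at 0.00813 /s, leaving d = 0.113 at 2.5 min.

3. Relaxation. The catalyst is regenerated, so step 4 is pseudo-first-order, with rate 0.0708 /s and half-life 0.163 min, shorter than the run.

4. Lag. Target's excess over its share, behind a feed decaying at the bleed rate, is (1 − share)·lag·d, where the lag, bleed/(relax − bleed), is 0.130. Here relaxation is 8.71 times the bleed.

5. Answers. Target is share·(1 − d) plus that excess: 0.244. Reckon gas uptake as equal to the bleed, and saturation is 0.976; isomerisation does not enter this reckoning.

The forecast gives 24.3% and 97.7%: “the target sits near its 1/3.8 equilibrium share of the product”.

The flask gives 24.3% and 97.7%, against my 24.4% and 97.6%, with dormant form at 11.4%. Put the lag to use at 1.25 min: dormant form stood at 20.4%, which gives target 22.9%, and the flask held 23.3%.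

For the neighbour flask with 4.5 × 10⁻⁵ M of catalyst, the lag becomes 0.848, and with the same d target reckons to 30.4%. That neighbour flask gave 31.6%, with dormant form at 16.0%.

Its constants are assumed; the run is a simulation.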